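## Analysis of the target

The target is a 2-arylbenzofuran. A furan ring is fused to benzo ring B, which carries a hydroxyl at C6 and a prenyl group at C7. C2 of the furan bears resorcinol ring A, with hydroxyls at C3' and C5' and prenyl groups at C2' and C6'. There is no stereocentre, and because ring A carries two identical ortho substituents, even slow rotation about the C2–C1' bond creates no isomers; only constitution has to be controlled. Every phenol sits ortho to a prenyl group, so Brønsted or Lewis acids can close 2,2-dimethylchroman rings, and the trisubstituted alkenes rule out hydrogenolysis, boron or aluminium halides and free electrophilic halogen late in the route. The difficulties are the placement of three C-prenyl groups without isomers, the crowding at C1' between two prenylated carbons, and a final deprotection that must free two phenols on the same ring without touching the alkenes. The strategy rests on the furan carbons C2 and C3. C3 is the former formyl carbon of a salicylaldehyde (ring B), and C2 is the former carboxyl carbon of a ring A benzoic acid. The two are already tied together through O1 as an aryl ester, so one reductive carbonyl–carbonyl coupling forms C2=C3 and the furan ring.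

## Retrosynthetic reasoning

**Unmasking the phenols (14 from 13).** The last operation is reserved for freeing the three hydroxyls, so that the acid-sensitive ortho-prenylphenol arrays exist only in the final compound. Methyl ethers were considered and rejected. Lewis acidic dealkylation would cyclise the prenyl groups onto the new phenols. Thiolate dealkylation would be expected to stall on ring A after the first methyl group, because the second displacement would have to expel an aryloxide that already carries a negative charge. The phenols are therefore carried as methoxymethyl acetals in 13, which dilute protic acid in methanol removes at room temperature.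

**Furan ring (13 from 12).** The C2=C3 bond is cut. Both carbons become carbonyl carbons: the formyl group on ring B and the acyl carbon of the ring A benzoate on O1. This is the only disconnection of the furan that lets the crowded C2–C1' bond come into the synthesis ready-made as part of a benzoic acid, so no cross-coupling is needed at a doubly ortho-substituted carbon. The forward reaction has to join two electrophilic carbons reductively, reduce the aldehyde before the ester, and close the five-membered ring faster than two aldehydes dimerise.

**Ester C–O bond (12 from 6 and 10, through 11).** Cutting the aryl ester gives acid 6 and salicylaldehyde 10, two fragments of similar size. The forward step is an acylation of a phenoxide by acid chloride 11. Both partners are ortho-disubstituted, so the acid is activated as strongly as possible, and under neutral conditions to spare the acetals.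

**Ring A fragment (6 from 5, 5 from 3 and 4, 3 from 2, 2 from 1).** The two Caryl–CH2 bonds at C2' and C6' are cut to dibromide 3 and stannane 4. Ipso substitution of bromine fixes the position of each prenyl group, which electrophilic or Claisen prenylation of a resorcinol would not. The carboxyl carbon is carried as a formyl group through the coupling. The formyl group activates the flanking C–Br bonds towards zerovalent palladium, and an aldehyde between two ortho substituents can still be oxidised to acid 6, whereas a similarly placed ester would resist hydrolysis. Dibromide 3 comes from bis-acetal 2, whose two alkoxy groups direct bromination to the two positions ortho to the formyl group, and 2 comes from dihydroxy aldehyde 1.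

**Ring B fragment (10 from 9, 9 from 7 and 8).** The acetal on O4 of 10 is cut first: in 9 the C2 hydroxyl is tied up in a hydrogen bond to the formyl group and the C4 hydroxyl is the more acidic, so one equivalent of alkylating agent suffices. The C3–CH2 bond of 9 is cut to 7 and bromide 8. C3 lies between both oxygens of 7 and is its most nucleophilic carbon, so direct nuclear prenylation reaches 9 in one step from a cheap aldehyde.

## Alternatives that were turned down

**Alternative 1: triple Claisen rearrangement on a bromine-blocked core.** The three Caryl–CH2 bonds at C7, C2' and C6' are cut together. Heating the tris(1,1-dimethylallyl) ether A2 should move each allyl unit to an ortho carbon and give A1, with bromine at C4' blocking the position between the two ring A oxygens. In its favour, all three prenyl groups arrive in one thermal step on a simple benzofuran, no tin or palladium is needed for them, and the phenols emerge free. Against it, the C6 ether can migrate to C5 as well as to C7, and the ring A migrations must end next to the bulky benzofuranyl group. The hot reaction mixture holds free ortho-prenylphenols that can cyclise to chromans, and the three tertiary allyl ethers of A2 are themselves prone to ionise. Bromine must afterwards be removed from A1 reductively in the presence of three alkenes and three phenols. On paper it could be shorter than the chosen route and it needs no protecting groups, which is conceded. The chosen route offers instead a fixed position for every prenyl group and a key step with one selectivity question, not three at once.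

**Alternative 2: Danheiser benzannulation of the benzo ring.** Ring B is cut at C3a–C4, C4–C5 and C6–C7. The ketene generated from acid chloride A4 with an amine base adds silyloxyalkyne A5, and the cyclobutenone opens and electrocyclises onto the furan to give A3. In its favour, the 6-oxy-7-prenyl pattern of ring B is set with complete regiocontrol and the route is convergent. On that point it is stronger than the direct C-prenylation used here. Against it, A3 carries a C4 hydroxyl that the target lacks, which costs a sulfonylation and a reduction. The 2,6-diprenyl ring A must still be made by the same coupling chemistry and then built into a 2,5-disubstituted furan acid. The electrocyclisation has to interrupt furan aromaticity, and the ring A methyl ethers of A3 bring back the dealkylation problem. The route is several steps longer, and the chosen strategy buys ring B intact and forms only the furan.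

**Alternative 3: aldol aromatisation of a triketone to ring A.** Ring A is cut at C1'–C6'. Base would enolise the terminal methylene of triketone A7, the enolate would attack the benzofuranyl ketone, and loss of water would give A6 with both ring A phenols free. In its favour, ring A arrives with both prenyl groups and without protecting groups, and only one acetal remains to be removed, a lighter endgame than three acetal cleavages. Against it, the required carbanion is the least acidic site of A7, so a polyanion is needed, and the electrophile is a conjugated, alpha-branched heteroaryl ketone. Pyranone formation by O-cyclisation is the usual fate of 1,3,5-triketones. Making A7 demands selective prenylation at one of two doubly activated positions, and the prenylated benzofuran acid still has to be made. The chosen route has close precedent for every bond-forming step and no ambiguous site of reaction on ring A.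

Key step: step 8

Remark: the target has no stereocentre, so no configuration has to be set; 3,5-dihydroxybenzaldehyde is taken as commercially available.

## Route

Step 1
Reactants: 1 3,5-dihydroxybenzaldehyde
Product: 2 3,5-bis(methoxymethoxy)benzaldehyde
Conditions: MOMCl (2.5 equiv), K2CO3, acetone, 0 °C to rt
Reagents that add atoms: chloromethyl methyl ether, COCCl
Why: Williamson-type O-alkylation of both phenoxides by a reactive alpha-chloro ether; the aldehyde is inert under these conditions.

Step 2
Reactants: 2 3,5-bis(methoxymethoxy)benzaldehyde
Product: 3 2,6-dibromo-3,5-bis(methoxymethoxy)benzaldehyde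
Conditions: NBS (2.2 equiv), MeCN, 0 °C to rt, dark
Reagents that add atoms: N-bromosuccinimide, O=C1CCC(=O)N1Br
Why: Electrophilic aromatic bromination; C2 and C6 are each para to one acetal oxygen and ortho to the other, whereas C4 is squeezed between both alkoxy groups, so the 2,6-dihalide typical of 3,5-dialkoxybenzoyl compounds should form, and no free HBr arises to attack the acetals.

Step 3
Reactants: 3 2,6-dibromo-3,5-bis(methoxymethoxy)benzaldehyde; 4 tributyl(3-methylbut-2-enyl)stannane
Product: 5 3,5-bis(methoxymethoxy)-2,6-bis(3-methylbut-2-enyl)benzaldehyde
Conditions: 4 (3 equiv), Pd(PPh3)4 (10 mol %), DMF, 100 °C, degassed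
Reagents that add atoms: none
Why: Twofold Stille coupling; the ortho formyl group speeds oxidative addition of zerovalent palladium into both C–Br bonds, and the allyl unit should be transferred through its unsubstituted terminus, giving the linear prenyl arene.

Step 4
Reactants: 5 3,5-bis(methoxymethoxy)-2,6-bis(3-methylbut-2-enyl)benzaldehyde
Product: 6 3,5-bis(methoxymethoxy)-2,6-bis(3-methylbut-2-enyl)benzoic acid
Conditions: NaClO2, NaH2PO4, 2-methylbut-2-ene (large excess), t-BuOH/THF/H2O, 0 °C to rt
Reagents that add atoms: sodium chlorite, [Na+].[O-]Cl=O
Why: Pinnick oxidation; chlorous acid adds to the formyl group and fragments without needing access to a tetrahedral acyl centre, the excess alkene traps hypochlorous acid before it reaches the prenyl groups, and the weakly acidic buffer spares the acetals.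

Step 5
Reactants: 7 2,4-dihydroxybenzaldehyde; 8 1-bromo-3-methylbut-2-ene
Product: 9 2,4-dihydroxy-3-(3-methylbut-2-enyl)benzaldehyde
Conditions: KOH, H2O, 0 °C to rt; chromatographic removal of O-alkylated and C5-alkylated material
Reagents that add atoms: none
Why: Nuclear C-alkylation of a resorcinol-type phenoxide; in water the oxygens are shielded by hydrogen bonding and C3, activated by both oxygens, is the most nucleophilic carbon, a known direct prenylation of 2,4-dihydroxyaryl carbonyl compounds.

Step 6
Reactants: 9 2,4-dihydroxy-3-(3-methylbut-2-enyl)benzaldehyde
Product: 10 2-hydroxy-4-(methoxymethoxy)-3-(3-methylbut-2-enyl)benzaldehyde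
Conditions: MOMCl (1.1 equiv), K2CO3, acetone, 0 °C
Reagents that add atoms: chloromethyl methyl ether, COCCl
Why: Selective O-alkylation; the C4 hydroxyl is para to the formyl group and the more acidic, while the C2 hydroxyl is held in a hydrogen bond to the formyl oxygen and stays free.

Step 7
Reactants: 6 3,5-bis(methoxymethoxy)-2,6-bis(3-methylbut-2-enyl)benzoic acid; 10 2-hydroxy-4-(methoxymethoxy)-3-(3-methylbut-2-enyl)benzaldehyde
Product: 12 6-formyl-3-(methoxymethoxy)-2-(3-methylbut-2-enyl)phenyl 3,5-bis(methoxymethoxy)-2,6-bis(3-methylbut-2-enyl)benzoate, via acid chloride 11 (not isolated)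
Conditions: 6, 1-chloro-N,N,2-trimethylprop-1-en-1-amine (1.05 equiv), CH2Cl2, 0 °C to rt, evaporate; then 10, NaH, THF, 0 °C, add crude 11, rt to 50 °C
Reagents that add atoms: none
Why: Acid chloride formation with an alpha-chloro enamine releases no HCl, so acetals and alkenes survive; acylation of the sodium phenoxide then follows the behaviour of 2,6-dialkylbenzoyl chlorides, which still acylate phenoxides because the chloride is a very good leaving group.

Step 8
Reactants: 12 6-formyl-3-(methoxymethoxy)-2-(3-methylbut-2-enyl)phenyl 3,5-bis(methoxymethoxy)-2,6-bis(3-methylbut-2-enyl)benzoate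
Product: 13 2-[3,5-bis(methoxymethoxy)-2,6-bis(3-methylbut-2-enyl)phenyl]-6-(methoxymethoxy)-7-(3-methylbut-2-enyl)benzofuran
Conditions: TiCl3 (8 equiv), Zn dust (16 equiv), DME, reflux 2 h; then 12 in DME added over 10 h (final ca. 0.005 M), reflux
Reagents that add atoms: none
Why: Low-valent titanium made from TiCl3 and Zn transfers an electron to the formyl group, the most easily reduced carbonyl of 12, giving a titanium-bound ketyl at the future C3. This carbon adds to the ester carbonyl held on O1 in a 5-exo-trig closure (the ring formed contains C3, C3a, C7a, O1 and C2, and the attacked C=O is exocyclic), and titanium then removes both oxygens of the 2,3-diolate, so the C2=C3 bond and the aromatic furan appear together. The closest known reaction type is the intramolecular McMurry-type oxo-ester coupling of O-acylated ortho-hydroxyaryl carbonyl compounds to benzofurans. No stereocentre remains, since the transient centres at C2 and C3 are erased on deoxygenation. Two selectivities are needed: the aldehyde is reduced before the ester because of its much less negative reduction potential, and ring closure beats pinacol dimerisation because the substrate is fed slowly at high dilution into excess reagent with the ester held ortho to the ketyl. The acyl carbon lies between two prenyl groups, but the attack is intramolecular and by a small benzylic centre, and this coupling is known to accept bulky acyl groups. Trisubstituted alkenes and aryl ethers are not reduced, and any acetal lost to the Lewis acidic chlorides would be harmless because all three are removed in the next step.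

Step 9
Reactants: 13 2-[3,5-bis(methoxymethoxy)-2,6-bis(3-methylbut-2-enyl)phenyl]-6-(methoxymethoxy)-7-(3-methylbut-2-enyl)benzofuran
Product: 14 5-[6-hydroxy-7-(3-methylbut-2-enyl)benzofuran-2-yl]-4,6-bis(3-methylbut-2-enyl)benzene-1,3-diol
Conditions: HCl (ca. 1 M) in MeOH/THF, 0 °C to rt, under argon; NaHCO3 quench
Reagents that add atoms: none
Why: Acid-catalysed acetal exchange with methanol through an oxocarbenium ion; this is fast at room temperature in dilute acid, whereas protonation of a trisubstituted alkene needs stronger acid or heat, so the three phenols should be freed before chroman formation sets in.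

## Compound list

1 | 3,5-dihydroxybenzaldehyde | O=Cc1cc(O)cc(O)c1 | starting material
2 | 3,5-bis(methoxymethoxy)benzaldehyde | O=Cc1cc(OCOC)cc(OCOC)c1 | intermediate
3 | 2,6-dibromo-3,5-bis(methoxymethoxy)benzaldehyde | O=Cc1c(Br)c(OCOC)cc(OCOC)c1Br | intermediate
4 | tributyl(3-methylbut-2-enyl)stannane | CCCC[Sn](CCCC)(CCCC)CC=C(C)C | starting material
5 | 3,5-bis(methoxymethoxy)-2,6-bis(3-methylbut-2-enyl)benzaldehyde | O=Cc1c(CC=C(C)C)c(OCOC)cc(OCOC)c1CC=C(C)C | intermediate
6 | 3,5-bis(methoxymethoxy)-2,6-bis(3-methylbut-2-enyl)benzoic acid | O=C(O)c1c(CC=C(C)C)c(OCOC)cc(OCOC)c1CC=C(C)C | intermediate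
7 | 2,4-dihydroxybenzaldehyde | O=Cc1ccc(O)cc1O | starting material
8 | 1-bromo-3-methylbut-2-ene | CC(C)=CCBr | starting material
9 | 2,4-dihydroxy-3-(3-methylbut-2-enyl)benzaldehyde | O=Cc1ccc(O)c(CC=C(C)C)c1O | intermediate
10 | 2-hydroxy-4-(methoxymethoxy)-3-(3-methylbut-2-enyl)benzaldehyde | O=Cc1ccc(OCOC)c(CC=C(C)C)c1O | intermediate
11 | 3,5-bis(methoxymethoxy)-2,6-bis(3-methylbut-2-enyl)benzoyl chloride | O=C(Cl)c1c(CC=C(C)C)c(OCOC)cc(OCOC)c1CC=C(C)C | intermediate
12 | 6-formyl-3-(methoxymethoxy)-2-(3-methylbut-2-enyl)phenyl 3,5-bis(methoxymethoxy)-2,6-bis(3-methylbut-2-enyl)benzoate | O=Cc1ccc(OCOC)c(CC=C(C)C)c1OC(=O)c1c(CC=C(C)C)c(OCOC)cc(OCOC)c1CC=C(C)C | intermediate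
13 | 2-[3,5-bis(methoxymethoxy)-2,6-bis(3-methylbut-2-enyl)phenyl]-6-(methoxymethoxy)-7-(3-methylbut-2-enyl)benzofuran | COCOc1cc(OCOC)c(CC=C(C)C)c(-c2cc3ccc(OCOC)c(CC=C(C)C)c3o2)c1CC=C(C)C | intermediate
14 | 5-[6-hydroxy-7-(3-methylbut-2-enyl)benzofuran-2-yl]-4,6-bis(3-methylbut-2-enyl)benzene-1,3-diol | CC(C)=CCc1c(O)cc(O)c(CC=C(C)C)c1-c1cc2ccc(O)c(CC=C(C)C)c2o1 | target

## Step count and least certain steps

Total step count: 9. Longest linear sequence: 7 (steps 1, 2, 3, 4, 7, 8, 9).

**Step 8 (key step).** Three processes could defeat the cyclisation. Aldehydes could couple with each other to pinacols or stilbenes. The formyl group could be reduced to the benzylic alcohol without ring closure. The ketyl could fail to reach the shielded acyl carbon, after which the ester would be cleaved reductively. All three follow from the aldehyde being the most reactive site and the ester carbon the most hindered. The fallback forms the same C2=C3 bond by a polar, redox-neutral intramolecular Wittig reaction and sets out from 12. The formyl group would be reduced chemoselectively (NaBH4, THF/MeOH, −20 °C) to 6-(hydroxymethyl)-3-(methoxymethoxy)-2-(3-methylbut-2-enyl)phenyl 3,5-bis(methoxymethoxy)-2,6-bis(3-methylbut-2-enyl)benzoate F1. The low temperature and the hindered acyl group should prevent migration of the ester to the benzylic oxygen. F1 would be converted under neutral conditions (CBr4, PPh3, CH2Cl2, 0 °C) into benzylic bromide F2. This would be quaternised with PPh3 in toluene to [2-[3,5-bis(methoxymethoxy)-2,6-bis(3-methylbut-2-enyl)benzoyloxy]-4-(methoxymethoxy)-3-(3-methylbut-2-enyl)benzyl]triphenylphosphonium bromide F3. Et3N in refluxing toluene would then give the ylide, which attacks the neighbouring ester carbonyl and eliminates the phosphine oxide to come back to the route at 13.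

**Step 7.** The acylation may be slow. Both partners are doubly ortho-substituted and the phenoxide of 10 is delocalised into the formyl group. Acid chloride 11 could meanwhile ionise and be captured by a neighbouring prenyl alkene, or be hydrolysed back to 6 on work-up. The fallback changes the order of events so that the acylating agent is activated by two halogens in place of two alkyl chains. From 3, chlorite oxidation would give 2,6-dibromo-3,5-bis(methoxymethoxy)benzoic acid F4. The same chloro enamine would give 2,6-dibromo-3,5-bis(methoxymethoxy)benzoyl chloride F5, an analogue of the 2,6-dihalobenzoyl chlorides used for difficult esterifications. F5 would acylate the sodium salt of 10 to 6-formyl-3-(methoxymethoxy)-2-(3-methylbut-2-enyl)phenyl 2,6-dibromo-3,5-bis(methoxymethoxy)benzoate F6. A twofold Stille coupling of F6 with 4 under the conditions of step 3 would return to the route at 12.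

**Step 3.** The stannane could couple through its substituted terminus and give 1,1-dimethylallyl isomers. The second coupling at the hindered position could stop short, or the bromide could be replaced by hydrogen. The fallback separates C–C bond formation from the installation of the trisubstituted alkene. From 3, twofold coupling with allyltributylstannane (Pd(PPh3)4, DMF) would give 2,6-diallyl-3,5-bis(methoxymethoxy)benzaldehyde F7, for which no allylic regiochemistry exists. Cross-metathesis with 2-methylbut-2-ene as solvent and second-generation Grubbs catalyst at 40 °C would convert both allyl groups into prenyl groups and return to the route at 5.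

**Step 5.** Site selectivity may be poor: alkylation at oxygen, at C5, or twice is to be expected beside the wanted C3 product, because several nucleophilic positions of the phenoxide compete. The fallback delivers the prenyl group by a sigmatropic shift from O4. From 7, alkylation of the more acidic C4 hydroxyl with 3-chloro-3-methylbut-1-yne (K2CO3, KI, CuI cat., acetone) would give 2-hydroxy-4-(2-methylbut-3-yn-2-yloxy)benzaldehyde F8. Semi-hydrogenation (H2, Pd on CaCO3 poisoned with Pb(OAc)2, quinoline, EtOAc) would give 2-hydroxy-4-(2-methylbut-3-en-2-yloxy)benzaldehyde F9. Heating in N,N-diethylaniline at about 130 °C would bring about the Claisen rearrangement. It is directed to C3 by the bond fixation that the chelated C2 hydroxyl imposes, and it returns to the route at 9.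

**Step 9.** A freed phenol could add across its neighbouring prenyl double bond under the acid to close a chroman ring. The alkenes could also take up HCl or methanol, and the electron-rich product could oxidise in air. The fallback avoids any free protic acid by exchanging the acetals for silyl ethers under buffered conditions. From 13, TMSOTf and 2,2'-bipyridyl in MeCN at 0 °C would give 2-[2,6-bis(3-methylbut-2-enyl)-3,5-bis(trimethylsilyloxy)phenyl]-7-(3-methylbut-2-enyl)-6-(trimethylsilyloxy)benzofuran F10, with the acetal carbon transferred to the bipyridyl. Neutral hydrolysis of F10 with water would give 14.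

## Further compounds

F1 | step 8 | 6-(hydroxymethyl)-3-(methoxymethoxy)-2-(3-methylbut-2-enyl)phenyl 3,5-bis(methoxymethoxy)-2,6-bis(3-methylbut-2-enyl)benzoate | OCc1ccc(OCOC)c(CC=C(C)C)c1OC(=O)c1c(CC=C(C)C)c(OCOC)cc(OCOC)c1CC=C(C)C
F2 | step 8 | 6-(bromomethyl)-3-(methoxymethoxy)-2-(3-methylbut-2-enyl)phenyl 3,5-bis(methoxymethoxy)-2,6-bis(3-methylbut-2-enyl)benzoate | BrCc1ccc(OCOC)c(CC=C(C)C)c1OC(=O)c1c(CC=C(C)C)c(OCOC)cc(OCOC)c1CC=C(C)C
F3 | step 8 | [2-[3,5-bis(methoxymethoxy)-2,6-bis(3-methylbut-2-enyl)benzoyloxy]-4-(methoxymethoxy)-3-(3-methylbut-2-enyl)benzyl]triphenylphosphonium bromide | [Br-].c1ccc(cc1)[P+](Cc1ccc(OCOC)c(CC=C(C)C)c1OC(=O)c1c(CC=C(C)C)c(OCOC)cc(OCOC)c1CC=C(C)C)(c1ccccc1)c1ccccc1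
F4 | step 7 | 2,6-dibromo-3,5-bis(methoxymethoxy)benzoic acid | O=C(O)c1c(Br)c(OCOC)cc(OCOC)c1Br
F5 | step 7 | 2,6-dibromo-3,5-bis(methoxymethoxy)benzoyl chloride | O=C(Cl)c1c(Br)c(OCOC)cc(OCOC)c1Br
F6 | step 7 | 6-formyl-3-(methoxymethoxy)-2-(3-methylbut-2-enyl)phenyl 2,6-dibromo-3,5-bis(methoxymethoxy)benzoate | O=Cc1ccc(OCOC)c(CC=C(C)C)c1OC(=O)c1c(Br)c(OCOC)cc(OCOC)c1Br
F7 | step 3 | 2,6-diallyl-3,5-bis(methoxymethoxy)benzaldehyde | O=Cc1c(CC=C)c(OCOC)cc(OCOC)c1CC=C
F8 | step 5 | 2-hydroxy-4-(2-methylbut-3-yn-2-yloxy)benzaldehyde | O=Cc1ccc(OC(C)(C)C#C)cc1O
F9 | step 5 | 2-hydroxy-4-(2-methylbut-3-en-2-yloxy)benzaldehyde | O=Cc1ccc(OC(C)(C)C=C)cc1O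
F10 | step 9 | 2-[2,6-bis(3-methylbut-2-enyl)-3,5-bis(trimethylsilyloxy)phenyl]-7-(3-methylbut-2-enyl)-6-(trimethylsilyloxy)benzofuran | C[Si](C)(C)Oc1cc(O[Si](C)(C)C)c(CC=C(C)C)c(-c2cc3ccc(O[Si](C)(C)C)c(CC=C(C)C)c3o2)c1CC=C(C)C
A1 | alternative 1 | 2-[4-bromo-3,5-dihydroxy-2,6-bis(3-methylbut-2-enyl)phenyl]-7-(3-methylbut-2-enyl)benzofuran-6-ol | CC(C)=CCc1c(O)c(Br)c(O)c(CC=C(C)C)c1-c1cc2ccc(O)c(CC=C(C)C)c2o1
A2 | alternative 1 | 2-[4-bromo-3,5-bis(2-methylbut-3-en-2-yloxy)phenyl]-6-(2-methylbut-3-en-2-yloxy)benzofuran | C=CC(C)(C)Oc1ccc2cc(-c3cc(OC(C)(C)C=C)c(Br)c(OC(C)(C)C=C)c3)oc2c1
A3 | alternative 2 | 2-[3,5-dimethoxy-2,6-bis(3-methylbut-2-enyl)phenyl]-7-(3-methylbut-2-enyl)-6-(triisopropylsilyloxy)benzofuran-4-ol | COc1cc(OC)c(CC=C(C)C)c(-c2cc3c(O)cc(O[Si](C(C)C)(C(C)C)C(C)C)c(CC=C(C)C)c3o2)c1CC=C(C)C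
A4 | alternative 2 | 2-[5-[3,5-dimethoxy-2,6-bis(3-methylbut-2-enyl)phenyl]furan-2-yl]-5-methylhex-4-enoyl chloride | O=C(Cl)C(CC=C(C)C)c1ccc(-c2c(CC=C(C)C)c(OC)cc(OC)c2CC=C(C)C)o1
A5 | alternative 2 | (triisopropylsilyloxy)ethyne | C#CO[Si](C(C)C)(C(C)C)C(C)C
A6 | alternative 3 | 2-[3,5-dihydroxy-2,6-bis(3-methylbut-2-enyl)phenyl]-6-(methoxymethoxy)-7-(3-methylbut-2-enyl)benzofuran | CC(C)=CCc1c(O)cc(O)c(CC=C(C)C)c1-c1cc2ccc(OCOC)c(CC=C(C)C)c2o1
A7 | alternative 3 | 1-[6-(methoxymethoxy)-7-(3-methylbut-2-enyl)benzofuran-2-yl]-9-methyl-2-(3-methylbut-2-enyl)dec-8-ene-1,3,5-trione | COCOc1ccc2cc(C(=O)C(CC=C(C)C)C(=O)CC(=O)CCC=C(C)C)oc2c1CC=C(C)C
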